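**Strategy.** The route rests on cutting the C3–C4 bond of the ten-membered carbocycle (C1–C10) and inserting a C(=O)–O unit there. The ring is first closed as a twelve-membered allyl β-keto lactone, reached by an intramolecular Nozaki–Hiyama–Kishi reaction. A palladium-catalysed decarboxylative allylation then expels CO2, joins C3 to C4 and contracts the macrolactone by two atoms, leaving the C2 ketone, the C3 oxygen and the Z-C5=C6 olefin in place. The step exploits the allylic position of C4 next to C5=C6 and the C2 carbonyl, which can enolise only toward C3 because C1 is quaternary. The precursor is a lactone-bridged macrolide carrying the finished cyclohexenone and a 9-O-linked cis-diol lactone.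

Key step: step 20

Numbering used in all names: ring B = ten-membered ring C1–C10 (C1 quaternary with CH3-15; C2 carbinol; C3 acetoxy carbon; C4 CH2; C5(CH3-16)=C6; C7 lactone O–CH; C8 tertiary carbinol; C9 acetoxy carbon; C10 ring-fusion CH). Ring A = C1, C10, C11(CH3-20), C12, C13, C14. Lactone = C7–O–C19(=O)–C17(CH3-18)–C8. β is the face of CH3-15.

Assumption: the (R)-oxazaborolidinium catalyst of step 2 and the (R,R)-ligand of step 20 are taken to give the sense of induction drawn; if either sense is found opposite, the antipodal catalyst or ligand is used with no other change.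

Step 1
Reactants: 1 pent-1-en-3-one
Product: 2 (Z)-3-(tert-butyldimethylsilyloxy)penta-1,3-diene
Conditions: TBSOTf, Et3N, Et2O, 0 °C
Reagents that add atoms: tert-butyldimethylsilyl triflate, CC(C)(C)[Si](C)(C)OS(=O)(=O)C(F)(F)F
Why: Soft enolisation of the ethyl ketone (silyl enol ether formation) should give the 2-silyloxy diene with the Z enol ether, the methyl group "outside" and so reactive in cycloaddition.

Step 2
Reactants: 2 (Z)-3-(tert-butyldimethylsilyloxy)penta-1,3-diene; 3 ethyl (E)-3-methyl-4-oxobut-2-enoate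
Product: 4 ethyl 2-formyl-2,6-dimethyl-5-(tert-butyldimethylsilyloxy)cyclohex-4-ene-1-carboxylate (C1: CH3 β, CHO α; C10: CO2Et β; C11: CH3 α; enol ether C12=C13)
Conditions: oxazaborolidinium triflimide from (R)-α,α-diphenylprolinol, o-tolylboroxine and HNTf2 (20 mol%), CH2Cl2, −78 to −40 °C
Reagents that add atoms: none
Why: Catalytic enantioselective Diels–Alder reaction in which the enol-ether terminus C11 bonds to C10 (β to the boron-bound formyl group) and C14 to C1; the E dienophile fixes C9 trans to C2, the formyl-endo transition state places CH3-20 α, and the chiral Lewis acid sets the absolute configuration at C1/C10.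

Step 3
Reactants: 4 Diels–Alder adduct
Product: 5 bis-dioxolane ester (C2 as 1,3-dioxolan-2-yl, C12 as ethylene ketal)
Conditions: ethylene glycol, TsOH (cat.), benzene, reflux, Dean–Stark
Reagents that add atoms: ethylene glycol, OCCO
Why: Acid-catalysed acetalisation converts the aldehyde and, after protodesilylation of the enol ether, the C12 ketone into dioxolanes, which masks both carbonyls for the organometallic steps and removes the ring olefin before the later osmylation.

Step 4
Reactants: 5 bis-dioxolane ester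
Product: 6 Weinreb amide at C9
Conditions: MeNH(OMe)·HCl, iPrMgCl, THF, −20 to 0 °C
Reagents that add atoms: N,O-dimethylhydroxylamine hydrochloride, CNOC.Cl
Why: Direct Weinreb amidation of the hindered ester by the magnesium amide; C10 stays in its more stable equatorial configuration.

Step 5
Reactants: 7 2,3-dibromopropene; 8 4-methoxybenzyl alcohol
Product: 9 2-bromoallyl 4-methoxybenzyl ether
Conditions: NaH, THF, 0 °C to rt
Reagents that add atoms: none
Why: Williamson ether synthesis by SN2 at the allylic bromide; the vinylic bromide is inert.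

Step 6
Reactants: 6 Weinreb amide; 9 2-bromoallyl 4-methoxybenzyl ether
Product: 10 C9 ketone bearing the 2-(PMB-oxymethyl)vinyl group (C8 vinylic, C7 = CH2OPMB)
Conditions: 9, t-BuLi (2 equiv), Et2O, −78 °C; then 6, −78 to −20 °C
Reagents that add atoms: none
Why: Bromine–lithium exchange gives the 2-lithioallyl ether, which adds once to the amide through the chelated tetrahedral intermediate (Weinreb ketone synthesis).

Step 7
Reactants: 10 C9 ketone
Product: 11 (9S)-allylic alcohol
Conditions: (S)-2-methyl-CBS-oxazaborolidine (0.3 equiv), catecholborane, toluene, −78 °C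
Reagents that add atoms: none
Why: Corey–Bakshi–Shibata reduction with the branched C10 side as the large group should give 9S, the same face that Felkin–Anh attack anti to C1 favours, so reagent and substrate are matched.

Step 8
Reactants: 11 (9S)-allylic alcohol
Product: 12 C9 methacrylate
Conditions: methacryloyl chloride, Et3N, DMAP (cat.), CH2Cl2, 0 °C to rt
Reagents that add atoms: methacryloyl chloride, C=C(C)C(=O)Cl
Why: DMAP-catalysed acylation of the secondary allylic alcohol.

Step 9
Reactants: 12 C9 methacrylate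
Product: 13 9,19-butenolide (3-methyl-4-(PMB-oxymethyl)furan-2(5H)-one, C5 of the furanone = C9)
Conditions: second-generation Hoveyda–Grubbs catalyst (10 mol%), toluene, 80 °C, argon sparge
Reagents that add atoms: none
Why: Ring-closing metathesis of the two 1,1-disubstituted olefins closes the five-membered α-methyl butenolide (tetrasubstituted olefin), driven by loss of ethene.

Step 10
Reactants: 13 9,19-butenolide
Product: 14 cis-8,17-diol of the 9,19-lactone
Conditions: OsO4 (10 mol%), NMO, citric acid, t-BuOH/H2O, 40 °C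
Reagents that add atoms: N-methylmorpholine N-oxide, C[N+]1([O-])CCOCC1; water, O
Why: Upjohn dihydroxylation of the only olefin in the molecule; OsO4 adds syn from the face opposite the C10 substituent on C9, which sets C8 and C17 as in the target.

Step 11
Reactants: 14 cis-8,17-diol bis-dioxolane
Product: 15 keto aldehyde (C2 CHO, C12 ketone, 8,17-diol, C7 OPMB)
Conditions: 1 M HCl, THF, 40 °C
Reagents that add atoms: water, O
Why: Acetal hydrolysis frees both carbonyls; lactone, tertiary diol and PMB ether should survive dilute aqueous acid.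

Step 12
Reactants: 15 keto aldehyde
Product: 17 C11α-trimethylsilyloxy C12 ketone (CH3-20 β; O8 and O17 as TMS ethers), via tris-silylated C11=C12 enol ether 16 (not isolated)
Conditions: TMSCl, Et3N, DMF, 80 °C; then mCPBA, NaHCO3, CH2Cl2, −20 °C
Reagents that add atoms: chlorotrimethylsilane, C[Si](C)(C)Cl; m-chloroperbenzoic acid, OOC(=O)c1cccc(Cl)c1
Why: House conditions give the thermodynamic, more substituted silyl enol ether and silylate the tertiary alcohols; Rubottom oxidation from the α face, anti to the C9 substituent on C10, installs the C11 oxygen with silyl transfer.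

Step 13
Reactants: 17 C11α-silyloxy ketone
Product: 18 C13=C14 enone aldehyde
Conditions: IBX, 4-methoxypyridine N-oxide, DMSO, rt
Reagents that add atoms: none
Why: IBX dehydrogenation of the ketone can only run toward C13–C14 because C11 is now quaternary, and the neopentylic aldehyde has no α-hydrogen.

Step 14
Reactants: 19 prop-2-yn-1-ol
Product: 20 (Z)-3-iodo-2-methylprop-2-en-1-ol
Conditions: MeMgBr, CuI (cat.), THF, −10 °C to rt; then I2
Reagents that add atoms: methylmagnesium bromide, C[Mg]Br; iodine, II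
Why: Alkoxide-directed copper-catalysed anti-carbomagnesiation of propargyl alcohol and iodinolysis of the vinylmagnesium give the Z iodide (iodine cis to CH2OH).

Step 15
Reactants: 20 (Z)-3-iodo-2-methylprop-2-en-1-ol; 21 (tert-butyldimethylsilyloxy)acetic acid
Product: 22 (Z)-3-iodo-2-methylallyl (tert-butyldimethylsilyloxy)acetate
Conditions: DCC, DMAP (cat.), CH2Cl2, 0 °C to rt
Reagents that add atoms: none
Why: Steglich esterification.

Step 16
Reactants: 18 enone aldehyde; 22 iodoallyl silyloxyacetate
Product: 23 aldol adduct (C2 carbinol, C3 OTBS, iodoallyl ester; C2/C3 epimers)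
Conditions: 22, LDA, THF, −78 °C; then 18, −78 °C
Reagents that add atoms: none
Why: Lithium-enolate aldol addition to the non-enolisable aldehyde, the most electrophilic carbonyl, kept at −78 °C to avoid ester-enolate Claisen rearrangement; the C2/C3 configurations are inconsequential because C2 is oxidised and C3 becomes enolisable.

Step 17
Reactants: 23 aldol adduct
Product: 24 C7 primary alcohol
Conditions: DDQ, CH2Cl2/pH 7 buffer, 0 °C
Reagents that add atoms: none
Why: Oxidative cleavage of the PMB ether by DDQ (benzylic hydride abstraction, then hydrolysis).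

Step 18
Reactants: 24 C7 primary alcohol
Product: 25 β-keto ester aldehyde (C2 ketone, C7 CHO)
Conditions: Dess–Martin periodinane, NaHCO3, CH2Cl2, rt
Reagents that add atoms: none
Why: Dess–Martin oxidation of both alcohols in one operation, giving the β-keto ester at C2 and the non-enolisable aldehyde at C7.

Step 19
Reactants: 25 β-keto ester aldehyde
Product: 27 twelve-membered allyl β-keto lactone (7S OTMS; 5Z; C3 epimers), via chromium alkoxide 26 (not isolated)
Conditions: CrCl2 (8 equiv), NiCl2 (2 mol%), DMF/THF, 0.003 M, rt; then TMSCl, imidazole (cat.), 0 °C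
Reagents that add atoms: chlorotrimethylsilane, C[Si](C)(C)Cl
Why: Intramolecular Nozaki–Hiyama–Kishi reaction: the alkenylchromium from the Z iodide adds chemoselectively to the aldehyde under high dilution; Felkin–Anh attack anti to the C8–OSiMe3 bond and past C17 should give 7S, and the alkoxide is silylated in the flask.

Step 20
Reactants: 27 twelve-membered allyl β-keto lactone
Product: 29 ring-contracted ten-membered ketone (C2 ketone, 3S OTBS, 5Z, 7S OTMS), via allylpalladium enolate 28 (not isolated)
Conditions: Pd2(dba)3 (5 mol%), (R,R)-DACH-phenyl Trost ligand (12 mol%), toluene, 0.005 M, 40 °C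
Reagents that add atoms: none
Why: Zerovalent palladium ionises the allylic C4–O bond (the only allylic ester, since the allylic C7 oxygen is a silyl ether), the β-keto carboxylate loses CO2, and the palladium-bound α-silyloxy enolate 28 is alkylated at C3 by the unsubstituted allyl terminus C4. The closest known reaction is the Tsuji decarboxylative allylation of allyl β-keto esters; because the ester lies inside the ring, loss of CO2 is a two-atom ring contraction. Ring B closes by attack at the terminal allyl carbon C4 with the allyl unit endocyclic (ten-membered), in preference to attack at the substituted terminus C6 (eight-membered ring, exocyclic olefin). The new stereocentre C3 is controlled by the chiral ligand, which selects the face of the Z(O)-enolate (silyloxy cis to the enolate oxygen, avoiding strain against quaternary C1). The step needs C- over O-allylation, C4 over C6 attack and retention of the Z olefin; the soft ion pair and the steric bias favour C4, and the anti-configured allyl complex is held by the short tether so that collapse should outrun syn–anti isomerisation. Enolate regiochemistry is secured by quaternary C1, and high dilution suppresses crossover.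

Step 21
Reactants: 29 ring-contracted ketone
Product: 30 pentaol (3-, 7-, 8-, 11-, 17-OH; 9,19-lactone; C2 and C12 ketones)
Conditions: HF·pyridine, pyridine, THF, 0 °C to rt
Reagents that add atoms: none
Why: Fluoride cleavage of all five silyl ethers, leaving lactone and ketones.

Step 22
Reactants: 30 pentaol
Product: 31 7,19-lactone (free 3-, 8-, 9-, 11-, 17-OH)
Conditions: (ClBu2Sn)2O (10 mol%), toluene, 80 °C
Reagents that add atoms: none
Why: Neutral distannoxane-catalysed transesterification moves the lactone from O9 to O7, which relieves the cis relationship of the C7 and C10 substituents on the lactone ring and turns the cis 8,17-diol of the 9-lactone into the trans diol of the target.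

Step 23
Reactants: 31 7,19-lactone
Product: 32 3,9-diacetate diketone
Conditions: Ac2O, pyridine, DMAP (cat.), CH2Cl2, 0 °C to rt
Reagents that add atoms: acetic anhydride, CC(=O)OC(C)=O
Why: Acetylation of the only two secondary alcohols (C3, C9); the tertiary alcohols should not react under these conditions.

Step 24
Reactants: 32 3,9-diacetate diketone
Product: 33 target CNP0199254.3
Conditions: (S)-2-methyl-CBS-oxazaborolidine (2.5 equiv), catecholborane, toluene/CH2Cl2, −78 to −40 °C
Reagents that add atoms: none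
Why: Corey–Bakshi–Shibata reduction of both ketones under reagent control: with the quaternary neighbours C11 and C1 as the large groups the (S)-reagent should give 12R (α-OH by 1,2-reduction of the enone) and 2S, while catecholborane leaves olefins and esters untouched.

**Compound list**

1 | pent-1-en-3-one | CCC(=O)C=C | starting material
2 | (Z)-3-(tert-butyldimethylsilyloxy)penta-1,3-diene | C/C=C(\O[Si](C)(C)C(C)(C)C)C=C | intermediate
3 | ethyl (E)-3-methyl-4-oxobut-2-enoate | CCOC(=O)/C=C(\C)C=O | starting material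
4 | ethyl 2-formyl-2,6-dimethyl-5-(tert-butyldimethylsilyloxy)cyclohex-4-ene-1-carboxylate; C1 (CH3 β, CHO α), C10 (CO2Et β), C11 (CH3 α) | CCOC(=O)[C@H]1[C@H](C)C(O[Si](C)(C)C(C)(C)C)=CC[C@]1(C)C=O | intermediate
5 | bis-dioxolane ester: C2 as 1,3-dioxolan-2-yl, C12 as ethylene ketal | CCOC(=O)[C@H]1[C@H](C)C2(OCCO2)CC[C@]1(C)C1OCCO1 | intermediate
6 | N-methoxy-N-methyl amide at C9 | CON(C)C(=O)[C@H]1[C@H](C)C2(OCCO2)CC[C@]1(C)C1OCCO1 | intermediate
7 | 2,3-dibromopropene | C=C(Br)CBr | starting material
8 | 4-methoxybenzyl alcohol | COc1ccc(CO)cc1 | starting material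
9 | 2-bromoallyl 4-methoxybenzyl ether | C=C(Br)COCc1ccc(OC)cc1 | intermediate
10 | C9 ketone with 2-(PMB-oxymethyl)vinyl group | C=C(COCc1ccc(OC)cc1)C(=O)[C@H]1[C@H](C)C2(OCCO2)CC[C@]1(C)C1OCCO1 | intermediate
11 | (9S)-allylic alcohol | C=C(COCc1ccc(OC)cc1)[C@@H](O)[C@H]1[C@H](C)C2(OCCO2)CC[C@]1(C)C1OCCO1 | intermediate
12 | C9 methacrylate | C=C(COCc1ccc(OC)cc1)[C@@H](OC(=O)C(C)=C)[C@H]1[C@H](C)C2(OCCO2)CC[C@]1(C)C1OCCO1 | intermediate
13 | 9,19-butenolide (α-methyl, β-CH2OPMB, C9 as in target) | CC1=C(COCc2ccc(OC)cc2)[C@@H](OC1=O)[C@H]1[C@H](C)C2(OCCO2)CC[C@]1(C)C1OCCO1 | intermediate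
14 | cis-8,17-diol 9,19-lactone, bis-dioxolane (C8, C17 as in target) | COc1ccc(COC[C@@]2(O)[C@](C)(O)C(=O)O[C@H]2[C@H]2[C@H](C)C3(OCCO3)CC[C@]2(C)C2OCCO2)cc1 | intermediate
15 | keto aldehyde: C2 CHO, C12 ketone, 8,17-diol, C7 OPMB | COc1ccc(COC[C@@]2(O)[C@](C)(O)C(=O)O[C@H]2[C@H]2[C@H](C)C(=O)CC[C@]2(C)C=O)cc1 | intermediate
16 | C11=C12 trimethylsilyl enol ether, 8,17-bis-TMS ether | COc1ccc(COC[C@@]2(O[Si](C)(C)C)[C@](C)(O[Si](C)(C)C)C(=O)O[C@H]2[C@H]2C(C)=C(O[Si](C)(C)C)CC[C@]2(C)C=O)cc1 | intermediate
17 | C11α-trimethylsilyloxy C12 ketone, 8,17-bis-TMS ether, C2 aldehyde | COc1ccc(COC[C@@]2(O[Si](C)(C)C)[C@](C)(O[Si](C)(C)C)C(=O)O[C@H]2[C@H]2[C@](C)(O[Si](C)(C)C)C(=O)CC[C@]2(C)C=O)cc1 | intermediate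
18 | C13=C14 enone aldehyde | COc1ccc(COC[C@@]2(O[Si](C)(C)C)[C@](C)(O[Si](C)(C)C)C(=O)O[C@H]2[C@H]2[C@](C)(O[Si](C)(C)C)C(=O)C=C[C@]2(C)C=O)cc1 | intermediate
19 | prop-2-yn-1-ol | C#CCO | starting material
20 | (Z)-3-iodo-2-methylprop-2-en-1-ol | OC/C(C)=C\I | intermediate
21 | (tert-butyldimethylsilyloxy)acetic acid | CC(C)(C)[Si](C)(C)OCC(=O)O | starting material
22 | (Z)-3-iodo-2-methylallyl (tert-butyldimethylsilyloxy)acetate | CC(C)(C)[Si](C)(C)OCC(=O)OC/C(C)=C\I | intermediate
23 | aldol adduct: C2 carbinol, C3 OTBS, iodoallyl ester (C2/C3 epimers) | COc1ccc(COC[C@@]2(O[Si](C)(C)C)[C@](C)(O[Si](C)(C)C)C(=O)O[C@H]2[C@H]2[C@](C)(O[Si](C)(C)C)C(=O)C=C[C@]2(C)C(O)C(O[Si](C)(C)C(C)(C)C)C(=O)OC/C(C)=C\I)cc1 | intermediate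
24 | C7 primary alcohol | OC[C@@]1(O[Si](C)(C)C)[C@](C)(O[Si](C)(C)C)C(=O)O[C@H]1[C@H]1[C@](C)(O[Si](C)(C)C)C(=O)C=C[C@]1(C)C(O)C(O[Si](C)(C)C(C)(C)C)C(=O)OC/C(C)=C\I | intermediate
25 | β-keto ester (C2 ketone, C3 epimers) with C7 aldehyde | O=C[C@@]1(O[Si](C)(C)C)[C@](C)(O[Si](C)(C)C)C(=O)O[C@H]1[C@H]1[C@](C)(O[Si](C)(C)C)C(=O)C=C[C@]1(C)C(=O)C(O[Si](C)(C)C(C)(C)C)C(=O)OC/C(C)=C\I | intermediate
26 | dichlorochromium alkoxide (trivalent chromium) of the macrocyclic 7-ol | CC(C)(C)[Si](C)(C)OC1C(=O)OC/C(C)=C\[C@H](O[Cr](Cl)Cl)[C@@]2(O[Si](C)(C)C)[C@](C)(O[Si](C)(C)C)C(=O)O[C@H]2[C@H]2[C@](C)(O[Si](C)(C)C)C(=O)C=C[C@]2(C)C1=O | intermediate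
27 | twelve-membered allyl β-keto lactone (ring C3–C(=O)–O–C4–C5=C6–C7–C8–C9–C10–C1–C2; 7S OTMS; 5Z; 9,19-lactone) | CC(C)(C)[Si](C)(C)OC1C(=O)OC/C(C)=C\[C@H](O[Si](C)(C)C)[C@@]2(O[Si](C)(C)C)[C@](C)(O[Si](C)(C)C)C(=O)O[C@H]2[C@H]2[C@](C)(O[Si](C)(C)C)C(=O)C=C[C@]2(C)C1=O | intermediate
28 | allylpalladium enolate: divalent palladium bound to C4 and to the C2 enolate oxygen (other ligands omitted) | [Pd]1C/C(C)=C\[C@H](O[Si](C)(C)C)[C@@]2(O[Si](C)(C)C)[C@](C)(O[Si](C)(C)C)C(=O)O[C@H]2[C@H]2[C@](C)(O[Si](C)(C)C)C(=O)C=C[C@]2(C)C(O1)=CO[Si](C)(C)C(C)(C)C | intermediate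
29 | ring-contracted ketone: ring B with C2 ketone, 3S OTBS, 5Z, 7S OTMS, 9,19-lactone, TMS ethers at O8, O11, O17 | CC(C)(C)[Si](C)(C)O[C@H]1C/C(C)=C\[C@H](O[Si](C)(C)C)[C@@]2(O[Si](C)(C)C)[C@](C)(O[Si](C)(C)C)C(=O)O[C@H]2[C@H]2[C@](C)(O[Si](C)(C)C)C(=O)C=C[C@]2(C)C1=O | intermediate
30 | pentaol with 9,19-lactone, C2 and C12 ketones | O[C@H]1C/C(C)=C\[C@H](O)[C@@]2(O)[C@](C)(O)C(=O)O[C@H]2[C@H]2[C@](C)(O)C(=O)C=C[C@]2(C)C1=O | intermediate
31 | 7,19-lactone with free 3-, 8-, 9-, 11-, 17-OH, C2 and C12 ketones | O[C@H]1C/C(C)=C\[C@@H]2OC(=O)[C@@](C)(O)[C@@]2(O)[C@@H](O)[C@H]2[C@](C)(O)C(=O)C=C[C@]2(C)C1=O | intermediate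
32 | 3,9-diacetate of 31 | CC(=O)O[C@H]1C/C(C)=C\[C@@H]2OC(=O)[C@@](C)(O)[C@@]2(O)[C@@H](OC(C)=O)[C@H]2[C@](C)(O)C(=O)C=C[C@]2(C)C1=O | intermediate
33 | CNP0199254.3: (1S,2S,3S,5Z,7S,8S,9S,10S,11S,12R,17S)-3,9-diacetoxy-2,8,11,12,17-pentahydroxy briarane 5,13-diene 19→7 lactone | CC(=O)O[C@H]1C/C(C)=C\[C@@H]2OC(=O)[C@@](C)(O)[C@@]2(O)[C@@H](OC(C)=O)[C@H]2[C@](C)(O)[C@H](O)C=C[C@]2(C)[C@@H]1O | target

**Step count.** Total: 24 steps. Longest linear sequence: 21 steps (steps 1–4, 6–13, 16–24).

**Steps most likely to fail**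

Step 20. Protonation of the transient enolate by the acidic substrate, or β-hydride loss from the allyl complex, may outrun C–C bond formation, and the face selection at C3 may be poor. Fallback, from 27: the ester is cleaved by iodide (LiI, EtOAc, 70 °C; SN2 at allylic C4), and the β-keto acid loses CO2 to leave the seco keto allylic iodide F1. The only enolisable position of F1 is C3, so its potassium enolate (KHMDS, THF, −78 to 0 °C, high dilution) closes ring B by intramolecular C-alkylation, and the route is rejoined at 29.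

Step 24. Axial hydride delivery anti to the axial CH3-20, the substrate's own preference, may override the reagent at C12. Fallback, from 32: Luche reduction (NaBH4, CeCl3·7H2O, MeOH, −78 °C) is allowed to follow the substrate and should give the 12β-alcohol, 12-epi-target F2, with C2 set by Felkin–Anh attack anti to the C3 acetoxy group. Mitsunobu reaction (chloroacetic acid, PPh3, DIAD, toluene) inverts only the allylic C12 carbinol to the 12α-chloroacetate F3, since the C2 carbinol is neopentylic and the others are tertiary. Thiourea and NaHCO3 in ethanol then remove the chloroacetate without touching the acetates and give 33.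

Step 9. The ruthenium carbene may fail to engage the second 1,1-disubstituted olefin, so that the tetrasubstituted ring olefin does not form. Fallback, from 11: Lemieux–Johnson cleavage (OsO4 cat., NaIO4, 2,6-lutidine, dioxane/H2O; no other olefin is present at this stage) gives the α-hydroxy ketone F4. Esterification with 2-(diethoxyphosphoryl)propanoic acid (EDC, DMAP) gives the phosphonate ester F5. Intramolecular Horner–Wadsworth–Emmons olefination (LiCl, DBU, MeCN) closes the butenolide and returns to 13.

Further compounds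
F1 | step 20 | seco keto allylic iodide (C2 ketone with C3H2 OTBS; C4 iodide; 5Z) | IC/C(C)=C\[C@H](O[Si](C)(C)C)[C@@]2(O[Si](C)(C)C)[C@](C)(O[Si](C)(C)C)C(=O)O[C@H]2[C@H]2[C@](C)(O[Si](C)(C)C)C(=O)C=C[C@]2(C)C(=O)CO[Si](C)(C)C(C)(C)C
F2 | step 24 | 12-epi-target (12β-OH) | CC(=O)O[C@H]1C/C(C)=C\[C@@H]2OC(=O)[C@@](C)(O)[C@@]2(O)[C@@H](OC(C)=O)[C@H]2[C@](C)(O)[C@@H](O)C=C[C@]2(C)[C@@H]1O
F3 | step 24 | 12α-chloroacetate of the target | CC(=O)O[C@H]1C/C(C)=C\[C@@H]2OC(=O)[C@@](C)(O)[C@@]2(O)[C@@H](OC(C)=O)[C@H]2[C@](C)(O)[C@H](OC(=O)CCl)C=C[C@]2(C)[C@@H]1O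
F4 | step 9 | α-hydroxy ketone (C8 ketone, 9S carbinol, C7 CH2OPMB) | COc1ccc(COCC(=O)[C@@H](O)[C@H]2[C@H](C)C3(OCCO3)CC[C@]2(C)C2OCCO2)cc1
F5 | step 9 | 9-O-[2-(diethoxyphosphoryl)propanoyl] ester of F4 | COc1ccc(COCC(=O)[C@@H](OC(=O)C(C)P(=O)(OCC)OCC)[C@H]2[C@H](C)C3(OCCO3)CC[C@]2(C)C2OCCO2)cc1
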